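## Retrosynthetic overview

- The ten-membered carbocycle is closed last, at C1–C2, by an intramolecular Nozaki–Hiyama–Kishi coupling of a Z-vinyl iodide with the C1 aldehyde; C2=C3 is then saturated, C1 oxidised to the ketone and C8 esterified.
- The 13-acetoxy-7(11)-butenolide comes from an α-methylene lactone: ozonolysis of C11=C13 to the enol, enol triflate, Stille hydroxymethylation, acetylation.
- Key disconnection C7–C8: intermolecular zinc Barbier allylation of a C8–C10/C1 aldehyde (fragment A) with a 3-(bromomethyl)butenolide carrying C2–C6 (fragment B); it sets C8 from C6.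
- Fragment B: Sharpless epoxidation of C-silylated (Z)-3-methylpent-2-en-4-yn-1-ol (C4, C5), Felkin vinylation (C6), acrylate ring-closing metathesis. Fragment A: Evans allylation (C10).
- Ring order: oxirane, then butenolide, then ten-membered carbocycle.

Assumption: germacrane numbering is used throughout (C1 ring ketone, C4/C5 oxirane, C6 lactone CH–O, C7=C11 butenolide alkene, C8 ester carbon, C10 CHMe, C12 lactone C=O, C13 CH2OAc); the target is read as 4R,5S,6S,8S,10R with an (E)-2-methylbut-2-enoate (tiglate) at O-8.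

## Route

Step 1
Reactants: 1 (S)-4-benzyl-3-propanoyl-1,3-oxazolidin-2-one; 2 allyl iodide
Product: 3 (S)-4-benzyl-3-[(2R)-2-methylpent-4-enoyl]-1,3-oxazolidin-2-one
Conditions: NaN(SiMe3)2, THF, −78 °C; then 2, −78 → −45 °C
Reagents that add atoms: allyl iodide (compound 2), C=CCI
Why: Evans asymmetric alkylation; the chelated sodium Z-enolate is allylated on the face opposite the benzyl group, which sets C10 as R.

Step 2
Reactants: 3 (S)-4-benzyl-3-[(2R)-2-methylpent-4-enoyl]-1,3-oxazolidin-2-one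
Product: 4 (R)-2-methylpent-4-en-1-ol
Conditions: LiBH4, H2O (1 equiv), Et2O, 0 °C
Reagents that add atoms: none
Why: Reductive cleavage of the N-acyl oxazolidinone gives the primary alcohol without touching the α-stereocentre and returns the auxiliary.

Step 3
Reactants: 4 (R)-2-methylpent-4-en-1-ol
Product: 5 (R)-1-methoxy-4-{[(2-methylpent-4-en-1-yl)oxy]methyl}benzene (PMB ether of 4)
Conditions: NaH, 4-methoxybenzyl chloride, Bu4NI (cat.), THF/DMF, 0 °C → rt
Reagents that add atoms: 4-methoxybenzyl chloride, COc1ccc(CCl)cc1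
Why: Williamson etherification protects the future C1 oxygen as a PMB ether that lasts until its oxidative removal in step 19.

Step 4
Reactants: 5 PMB ether of (R)-2-methylpent-4-en-1-ol
Product: 6 (R)-4-[(4-methoxybenzyl)oxy]-3-methylbutanal (fragment A)
Conditions: O3, CH2Cl2/MeOH, −78 °C (stopped at first blue tint); PPh3, −78 °C → rt
Reagents that add atoms: ozone, [O-][O+]=O
Why: Ozonolysis with reductive work-up cleaves the terminal alkene far faster than ozone attacks the anisyl ring and gives the C8 aldehyde; the stereocentre is β and cannot epimerise.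

Step 5
Reactants: 7 (Z)-3-methylpent-2-en-4-yn-1-ol
Product: 9 (Z)-3-methyl-5-(trimethylsilyl)pent-2-en-4-yn-1-ol, via bis-silylated enynol 8 (not isolated)
Conditions: n-BuLi (2.2 equiv), THF, −78 °C; Me3SiCl (2.3 equiv), → 0 °C; then 1 M aq. HCl, rt
Reagents that add atoms: chlorotrimethylsilane, C[Si](C)(C)Cl
Why: Double deprotonation and silylation, then selective hydrolysis of the labile O–Si bond, caps the terminal alkyne for the Grignard, metathesis, zinc and palladium steps.

Step 6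
Reactants: 9 (Z)-3-methyl-5-(trimethylsilyl)pent-2-en-4-yn-1-ol
Product: 10 [(2S,3R)-3-methyl-3-[(trimethylsilyl)ethynyl]oxiran-2-yl]methanol
Conditions: Ti(OiPr)4 (10 mol %), L-(+)-diethyl tartrate (12 mol %), t-BuOOH, 4 Å MS, CH2Cl2, −20 °C
Reagents that add atoms: tert-butyl hydroperoxide, CC(C)(C)OO
Why: Sharpless asymmetric epoxidation; with L-(+)-tartrate this nerol-type Z-allylic alcohol gives the (2S,3R)-epoxy alcohol (C5 S, C4 R), and the Z geometry becomes the cis relationship of C3 and C6 on the oxirane.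

Step 7
Reactants: 10 [(2S,3R)-3-methyl-3-[(trimethylsilyl)ethynyl]oxiran-2-yl]methanol
Product: 11 (2R,3R)-3-methyl-3-[(trimethylsilyl)ethynyl]oxirane-2-carbaldehyde
Conditions: Dess–Martin periodinane, NaHCO3, CH2Cl2, 0 °C → rt
Reagents that add atoms: none
Why: Dess–Martin oxidation; the oxirane α-carbon does not enolise, so the epoxy aldehyde keeps its configuration (the descriptor at C2 changes only by priority).

Step 8
Reactants: 11 (2R,3R)-3-methyl-3-[(trimethylsilyl)ethynyl]oxirane-2-carbaldehyde; 12 vinylmagnesium bromide (CH2=CHMgBr)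
Product: 13 (1S)-1-[(2S,3R)-3-methyl-3-[(trimethylsilyl)ethynyl]oxiran-2-yl]prop-2-en-1-ol
Conditions: 12, THF, −78 °C; aq. work-up
Reagents that add atoms: vinylmagnesium bromide (compound 12), C=C[Mg]Br
Why: Grignard 1,2-addition under Felkin–Anh/Cornforth control, reinforced by the cis substituent of the oxirane, places the vinyl group anti to the epoxide C–O bond and sets C6 as S; the minor epimer is removed by chromatography.

Step 9
Reactants: 13 (1S)-1-[(2S,3R)-oxiranyl]prop-2-en-1-ol; 14 2-(bromomethyl)acrylic acid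
Product: 15 (1S)-1-[(2S,3R)-3-methyl-3-[(trimethylsilyl)ethynyl]oxiran-2-yl]prop-2-en-1-yl 2-(bromomethyl)acrylate
Conditions: 14, DCC, DMAP (5 mol %), CH2Cl2, 0 °C
Reagents that add atoms: 2-(bromomethyl)acrylic acid (compound 14), C=C(CBr)C(=O)O
Why: Steglich esterification attaches the acrylate that carries the allylic bromide, with retention at C6.

Step 10
Reactants: 15 2-(bromomethyl)acrylate ester
Product: 16 (5S)-3-(bromomethyl)-5-[(2S,3R)-3-methyl-3-[(trimethylsilyl)ethynyl]oxiran-2-yl]furan-2(5H)-one (fragment B)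
Conditions: second-generation Hoveyda–Grubbs catalyst (5 mol %), toluene (0.01 M), 80 °C
Reagents that add atoms: none
Why: Ring-closing metathesis forms the five-membered butenolide with loss of ethylene; the hindered silyl-capped alkyne is not expected to compete.

Step 11
Reactants: 16 bromomethyl butenolide (fragment B); 6 (R)-4-[(4-methoxybenzyl)oxy]-3-methylbutanal (fragment A)
Product: 18 (4R,5S)-4-[(1S,3R)-1-hydroxy-4-[(4-methoxybenzyl)oxy]-3-methylbutyl]-3-methylidene-5-[(2S,3R)-3-methyl-3-[(trimethylsilyl)ethynyl]oxiran-2-yl]oxolan-2-one, via allylzinc bromide 17 (not isolated)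
Conditions: Zn dust (activated), THF/sat. aq. NH4Cl, 0 °C → rt
Reagents that add atoms: none
Why: Barbier-type carbonyl allylation; the allylzinc adds through its γ-carbon (C7) via a closed chair transition state, anti to the C6 substituent and with the aldehyde chain equatorial, which gives the 6,7-trans lactone and the 8S carbinol.

Step 12
Reactants: 18 Barbier adduct
Product: 19 C8 triethylsilyl ether of 18
Conditions: Et3SiOTf, 2,6-lutidine, CH2Cl2, −78 °C
Reagents that add atoms: triethylsilyl trifluoromethanesulfonate, CC[Si](CC)(CC)OS(=O)(=O)C(F)(F)F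
Why: Silylation blocks the secondary C8 alcohol during enol triflation, the oxidations and the macrocyclisation.

Step 13
Reactants: 19 silyl ether of the α-methylene lactone
Product: 21 (5S)-3-hydroxy-4-[(1S,3R)-4-[(4-methoxybenzyl)oxy]-3-methyl-1-(triethylsilyloxy)butyl]-5-[(2S,3R)-3-methyl-3-[(trimethylsilyl)ethynyl]oxiran-2-yl]furan-2(5H)-one, via α-keto lactone 20 (not isolated)
Conditions: O3, CH2Cl2, −78 °C; Me2S, −78 °C → rt
Reagents that add atoms: ozone, [O-][O+]=O
Why: Ozonolysis of the exocyclic methylene gives the α-keto lactone, which tautomerises to the conjugated enol (an isotetronic acid); this creates the C7=C11 double bond and erases the C7 stereocentre.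

Step 14
Reactants: 21 enol (isotetronic acid)
Product: 22 C11 enol triflate of 21
Conditions: PhNTf2, Et3N, DMAP (cat.), CH2Cl2, 0 °C → rt
Reagents that add atoms: N-phenylbis(trifluoromethanesulfonimide), O=S(=O)(N(c1ccccc1)S(=O)(=O)C(F)(F)F)C(F)(F)F
Why: O-sulfonylation of the acidic enol gives the vinyl triflate needed for cross-coupling.

Step 15
Reactants: 22 enol triflate; 23 (tributylstannyl)methanol (Bu3SnCH2OH)
Product: 24 (5S)-3-(hydroxymethyl)-4-[(1S,3R)-4-[(4-methoxybenzyl)oxy]-3-methyl-1-(triethylsilyloxy)butyl]-5-[(2S,3R)-3-methyl-3-[(trimethylsilyl)ethynyl]oxiran-2-yl]furan-2(5H)-one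
Conditions: 23, Pd(PPh3)4 (10 mol %), LiCl, 1,4-dioxane, 90 °C; stopped as soon as 22 is consumed
Reagents that add atoms: (tributylstannyl)methanol (compound 23), CCCC[Sn](CO)(CCCC)CCCC
Why: Stille cross-coupling replaces the triflate by the hydroxymethyl group (C13) with retention of the tetrasubstituted alkene.

Step 16
Reactants: 24 hydroxymethyl butenolide
Product: 25 C13 acetate of 24
Conditions: Ac2O, pyridine, DMAP (cat.), CH2Cl2, 0 °C
Reagents that add atoms: acetic anhydride, CC(=O)OC(C)=O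
Why: Acetylation installs the C13 acetate of the target and protects this alcohol in the later oxidations.

Step 17
Reactants: 25 silyl alkyne acetate
Product: 26 1-iodoalkyne (C2-iodo) corresponding to 25
Conditions: N-iodosuccinimide, AgNO3 (10 mol %), acetone, rt, dark
Reagents that add atoms: N-iodosuccinimide, O=C1CCC(=O)N1I
Why: Silver-catalysed iododesilylation converts the C-silyl alkyne directly into the iodoalkyne under neutral conditions.

Step 18
Reactants: 26 iodoalkyne
Product: 27 (Z)-vinyl iodide (C2=C3) corresponding to 26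
Conditions: 2-nitrobenzenesulfonohydrazide, Et3N, THF/i-PrOH, rt
Reagents that add atoms: none
Why: Diimide reduction adds hydrogen cis to the iodoalkyne and gives the Z-vinyl iodide; the tetrasubstituted butenolide alkene is inert to diimide.

Step 19
Reactants: 27 (Z)-vinyl iodide PMB ether
Product: 28 primary C1 alcohol corresponding to 27
Conditions: DDQ, CH2Cl2/pH 7 buffer, 0 °C
Reagents that add atoms: none
Why: Oxidative PMB cleavage frees the C1 alcohol without affecting the silyl ether, acetate, epoxide or vinyl iodide.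

Step 20
Reactants: 28 primary alcohol
Product: 29 C1 aldehyde corresponding to 28
Conditions: Dess–Martin periodinane, NaHCO3, CH2Cl2, 0 °C → rt
Reagents that add atoms: none
Why: Buffered Dess–Martin oxidation gives the aldehyde without epimerising the adjacent C10 stereocentre.

Step 21
Reactants: 29 iodo-aldehyde
Product: 30 (1RS,2Z,4R,5S,6S,8S,10R)-13-acetoxy-4,5-epoxy-1-hydroxy-8-(triethylsilyloxy)germacra-2,7(11)-dien-12,6-olide
Conditions: CrCl2 (10 equiv), NiCl2 (cat.), DMSO, rt, 0.003 M, slow addition of 29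
Reagents that add atoms: none
Why: Intramolecular Nozaki–Hiyama–Kishi reaction closes the ten-membered ring at C1–C2 with retention of the Z-alkene; the C1 carbinol forms as an epimer mixture that is removed by the later oxidation.

Step 22
Reactants: 30 macrocyclic allylic alcohol
Product: 31 (1RS,4R,5S,6S,8S,10R)-13-acetoxy-4,5-epoxy-1-hydroxy-8-(triethylsilyloxy)germacr-7(11)-en-12,6-olide
Conditions: 2-nitrobenzenesulfonohydrazide (excess, in portions), Et3N, THF/i-PrOH, rt
Reagents that add atoms: none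
Why: Diimide reduction saturates the cis ring alkene without hydrogenolysis of the neighbouring oxirane and leaves the tetrasubstituted butenolide alkene intact.

Step 23
Reactants: 31 saturated macrocyclic alcohol
Product: 32 (4R,5S,6S,8S,10R)-13-acetoxy-4,5-epoxy-1-oxo-8-(triethylsilyloxy)germacr-7(11)-en-12,6-olide
Conditions: Dess–Martin periodinane, NaHCO3, CH2Cl2, rt
Reagents that add atoms: none
Why: Dess–Martin oxidation converts both C1 epimers into the ring ketone under non-epimerising conditions.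

Step 24
Reactants: 32 silyl ether ketone
Product: 33 (4R,5S,6S,8S,10R)-13-acetoxy-4,5-epoxy-8-hydroxy-1-oxogermacr-7(11)-en-12,6-olide
Conditions: HF·pyridine, pyridine, THF, 0 °C
Reagents that add atoms: none
Why: Buffered fluoride desilylation frees the C8 alcohol and preserves the epoxide, the acetate and the C10 stereocentre.

Step 25
Reactants: 33 C8 alcohol; 34 tigloyl chloride
Product: 35 (4R,5S,6S,8S,10R)-13-acetoxy-4,5-epoxy-1-oxo-8-[(E)-2-methylbut-2-enoyloxy]germacr-7(11)-en-12,6-olide (target)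
Conditions: 34, pyridine, DMAP (cat.), CH2Cl2, 0 °C → rt
Reagents that add atoms: tigloyl chloride (compound 34), C/C=C(\C)C(Cl)=O
Why: DMAP-catalysed acylation with the (E)-acid chloride gives the tiglate with retention at C8; any transannular hemiketal of 33 is in equilibrium with the hydroxy ketone that is acylated.

## Compound list

1 | (S)-4-benzyl-3-propanoyl-1,3-oxazolidin-2-one | CCC(=O)N1[C@@H](Cc2ccccc2)COC1=O | starting material
2 | allyl iodide | C=CCI | starting material
3 | (S)-4-benzyl-3-[(2R)-2-methylpent-4-enoyl]-1,3-oxazolidin-2-one | C=CC[C@@H](C)C(=O)N1[C@@H](Cc2ccccc2)COC1=O | intermediate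
4 | (R)-2-methylpent-4-en-1-ol | C=CC[C@@H](C)CO | intermediate
5 | (R)-1-methoxy-4-{[(2-methylpent-4-en-1-yl)oxy]methyl}benzene | C=CC[C@@H](C)COCc1ccc(OC)cc1 | intermediate
6 | (R)-4-[(4-methoxybenzyl)oxy]-3-methylbutanal (fragment A) | O=CC[C@@H](C)COCc1ccc(OC)cc1 | intermediate
7 | (Z)-3-methylpent-2-en-4-yn-1-ol | C#C/C(C)=C\CO | starting material
8 | (Z)-trimethyl{[3-methyl-5-(trimethylsilyl)pent-2-en-4-yn-1-yl]oxy}silane | C[Si](C)(C)C#C/C(C)=C\CO[Si](C)(C)C | intermediate (not isolated)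
9 | (Z)-3-methyl-5-(trimethylsilyl)pent-2-en-4-yn-1-ol | C[Si](C)(C)C#C/C(C)=C\CO | intermediate
10 | [(2S,3R)-3-methyl-3-[(trimethylsilyl)ethynyl]oxiran-2-yl]methanol | C[Si](C)(C)C#C[C@@]1(C)O[C@H]1CO | intermediate
11 | (2R,3R)-3-methyl-3-[(trimethylsilyl)ethynyl]oxirane-2-carbaldehyde | C[Si](C)(C)C#C[C@@]1(C)O[C@H]1C=O | intermediate
12 | vinylmagnesium bromide | C=C[Mg]Br | starting material
13 | (1S)-1-[(2S,3R)-3-methyl-3-[(trimethylsilyl)ethynyl]oxiran-2-yl]prop-2-en-1-ol | C[Si](C)(C)C#C[C@@]1(C)O[C@H]1[C@@H](O)C=C | intermediate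
14 | 2-(bromomethyl)acrylic acid | C=C(CBr)C(=O)O | starting material
15 | (1S)-1-[(2S,3R)-3-methyl-3-[(trimethylsilyl)ethynyl]oxiran-2-yl]prop-2-en-1-yl 2-(bromomethyl)acrylate | C[Si](C)(C)C#C[C@@]1(C)O[C@H]1[C@@H](OC(=O)C(=C)CBr)C=C | intermediate
16 | (5S)-3-(bromomethyl)-5-[(2S,3R)-3-methyl-3-[(trimethylsilyl)ethynyl]oxiran-2-yl]furan-2(5H)-one (fragment B) | C[Si](C)(C)C#C[C@@]1(C)O[C@H]1[C@H]1OC(=O)C(CBr)=C1 | intermediate
17 | allylzinc bromide from 16 (bromozinc on C13) | C[Si](C)(C)C#C[C@@]1(C)O[C@H]1[C@H]1OC(=O)C(C[Zn]Br)=C1 | intermediate (not isolated)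
18 | (4R,5S)-4-[(1S,3R)-1-hydroxy-4-[(4-methoxybenzyl)oxy]-3-methylbutyl]-3-methylidene-5-[(2S,3R)-3-methyl-3-[(trimethylsilyl)ethynyl]oxiran-2-yl]oxolan-2-one (6S,7R,8S,10R) | C[Si](C)(C)C#C[C@@]1(C)O[C@H]1[C@H]1OC(=O)C(=C)[C@@H]1[C@@H](O)C[C@@H](C)COCc1ccc(OC)cc1 | intermediate
19 | C8 triethylsilyl ether of 18 | C[Si](C)(C)C#C[C@@]1(C)O[C@H]1[C@H]1OC(=O)C(=C)[C@@H]1[C@@H](O[Si](CC)(CC)CC)C[C@@H](C)COCc1ccc(OC)cc1 | intermediate
20 | α-keto lactone (C11 ketone) from 19 | C[Si](C)(C)C#C[C@@]1(C)O[C@H]1[C@H]1OC(=O)C(=O)[C@@H]1[C@@H](O[Si](CC)(CC)CC)C[C@@H](C)COCc1ccc(OC)cc1 | intermediate (not isolated)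
21 | (5S)-3-hydroxy-4-[(1S,3R)-4-[(4-methoxybenzyl)oxy]-3-methyl-1-(triethylsilyloxy)butyl]-5-[(2S,3R)-3-methyl-3-[(trimethylsilyl)ethynyl]oxiran-2-yl]furan-2(5H)-one | C[Si](C)(C)C#C[C@@]1(C)O[C@H]1[C@H]1OC(=O)C(O)=C1[C@@H](O[Si](CC)(CC)CC)C[C@@H](C)COCc1ccc(OC)cc1 | intermediate
22 | C11 enol triflate of 21 | C[Si](C)(C)C#C[C@@]1(C)O[C@H]1[C@H]1OC(=O)C(OS(=O)(=O)C(F)(F)F)=C1[C@@H](O[Si](CC)(CC)CC)C[C@@H](C)COCc1ccc(OC)cc1 | intermediate
23 | (tributylstannyl)methanol | CCCC[Sn](CO)(CCCC)CCCC | starting material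
24 | 3-(hydroxymethyl)butenolide (C13 alcohol) | C[Si](C)(C)C#C[C@@]1(C)O[C@H]1[C@H]1OC(=O)C(CO)=C1[C@@H](O[Si](CC)(CC)CC)C[C@@H](C)COCc1ccc(OC)cc1 | intermediate
25 | 3-(acetoxymethyl)butenolide (C13 acetate) with silyl alkyne | C[Si](C)(C)C#C[C@@]1(C)O[C@H]1[C@H]1OC(=O)C(COC(C)=O)=C1[C@@H](O[Si](CC)(CC)CC)C[C@@H](C)COCc1ccc(OC)cc1 | intermediate
26 | iodoalkyne corresponding to 25 | IC#C[C@@]1(C)O[C@H]1[C@H]1OC(=O)C(COC(C)=O)=C1[C@@H](O[Si](CC)(CC)CC)C[C@@H](C)COCc1ccc(OC)cc1 | intermediate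
27 | (Z)-vinyl iodide with PMB ether | I/C=C\[C@@]1(C)O[C@H]1[C@H]1OC(=O)C(COC(C)=O)=C1[C@@H](O[Si](CC)(CC)CC)C[C@@H](C)COCc1ccc(OC)cc1 | intermediate
28 | (Z)-vinyl iodide with free C1 alcohol | I/C=C\[C@@]1(C)O[C@H]1[C@H]1OC(=O)C(COC(C)=O)=C1[C@@H](O[Si](CC)(CC)CC)C[C@@H](C)CO | intermediate
29 | (Z)-vinyl iodide with C1 aldehyde | I/C=C\[C@@]1(C)O[C@H]1[C@H]1OC(=O)C(COC(C)=O)=C1[C@@H](O[Si](CC)(CC)CC)C[C@@H](C)C=O | intermediate
30 | (1RS,2Z,4R,5S,6S,8S,10R)-13-acetoxy-4,5-epoxy-1-hydroxy-8-(triethylsilyloxy)germacra-2,7(11)-dien-12,6-olide | CC[Si](CC)(CC)O[C@H]1C[C@@H](C)C(O)/C=C\[C@@]2(C)O[C@H]2[C@H]2OC(=O)C(COC(C)=O)=C12 | intermediate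
31 | (1RS,4R,5S,6S,8S,10R)-13-acetoxy-4,5-epoxy-1-hydroxy-8-(triethylsilyloxy)germacr-7(11)-en-12,6-olide | CC[Si](CC)(CC)O[C@H]1C[C@@H](C)C(O)CC[C@@]2(C)O[C@H]2[C@H]2OC(=O)C(COC(C)=O)=C12 | intermediate
32 | (4R,5S,6S,8S,10R)-13-acetoxy-4,5-epoxy-1-oxo-8-(triethylsilyloxy)germacr-7(11)-en-12,6-olide | CC[Si](CC)(CC)O[C@H]1C[C@@H](C)C(=O)CC[C@@]2(C)O[C@H]2[C@H]2OC(=O)C(COC(C)=O)=C12 | intermediate
33 | (4R,5S,6S,8S,10R)-13-acetoxy-4,5-epoxy-8-hydroxy-1-oxogermacr-7(11)-en-12,6-olide | O[C@H]1C[C@@H](C)C(=O)CC[C@@]2(C)O[C@H]2[C@H]2OC(=O)C(COC(C)=O)=C12 | intermediate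
34 | tigloyl chloride, (E)-2-methylbut-2-enoyl chloride | C/C=C(\C)C(Cl)=O | starting material
35 | (4R,5S,6S,8S,10R)-13-acetoxy-4,5-epoxy-1-oxo-8-[(E)-2-methylbut-2-enoyloxy]germacr-7(11)-en-12,6-olide | C/C=C(\C)C(=O)O[C@H]1C[C@@H](C)C(=O)CC[C@@]2(C)O[C@H]2[C@H]2OC(=O)C(COC(C)=O)=C12 | target

## Step count and risks

Total steps: 25. Longest linear sequence: 21 steps (7 → 9 → 10 → 11 → 13 → 15 → 16, then steps 11–25 to 35). Fragment A takes 4 steps (1 → 6).

Steps most likely to fail:

Step 10 (metathesis to the bromomethyl butenolide; the 1,1-disubstituted bromo-acrylate may close slowly or the alkyne may interfere). The fallback builds the lactone by a second carbonyl allylation instead of metathesis and sets out from epoxy aldehyde 11. Zinc and ethyl 2-(bromomethyl)acrylate in THF/aqueous NH4Cl give, again under Felkin control, ethyl (4S)-4-hydroxy-2-methylidene-4-[(2S,3R)-3-methyl-3-[(trimethylsilyl)ethynyl]oxiran-2-yl]butanoate F1. Warming with a trace of pyridinium p-toluenesulfonate lactonises it to the 5-substituted α-methylene-γ-butyrolactone F2. Wohl–Ziegler bromination (N-bromosuccinimide, azobisisobutyronitrile, PhCF3, 80 °C) abstracts the allylic C7 hydrogen and delivers bromine to C13 with the double bond moving into the ring. This is bromolactone 16, where the route resumes.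

Step 15 (Stille coupling on a hindered tetrasubstituted triflate, in a molecule whose alkynyl oxirane zerovalent palladium can also attack once the triflate is gone). The fallback is a palladium-free transposition that keeps C13 and sets out from silyl ether 19. OsO4 (cat.) with N-methylmorpholine N-oxide dihydroxylates the exocyclic alkene from the face opposite the C8 side chain to give the 11,13-diol F3. Ac2O with 2,4,6-collidine acetylates only the primary hydroxyl to give the 13-acetoxy-11-hydroxy lactone F4. Syn-dehydration with the Burgess reagent (toluene, 50 °C) removes the tertiary hydroxyl together with the cis H-7 and gives the 13-acetoxy butenolide 25, where the route resumes; steps 13–16 are bypassed. The regiochemistry of this dehydration is the uncertain point.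

Step 21 (ten-membered ring closure; a vinylchromium next to an oxirane, Lewis-acidic CrCl2 and competing dimerisation). The fallback closes the same C2=C3 bond by ring-closing metathesis and sets out from acetate 25. AgNO3-catalysed protodesilylation (acetone/water, 2,6-lutidine) gives the terminal alkyne F5. Lindlar semi-hydrogenation (H2, Pd on CaCO3 poisoned with Pb(OAc)2, quinoline) gives the vinyl oxirane F6. DDQ and then Dess–Martin periodinane give the primary alcohol F7 and the aldehyde F8. Vinylmagnesium bromide 12 at −78 °C adds to the aldehyde to give the allylic alcohol F9. Second-generation Grubbs catalyst at high dilution closes the ring with loss of ethylene to give the Z-cyclodecene 30 or its E isomer F10. Either is reduced by diimide as in step 22 to 31, where the route resumes.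

Further compounds
F1 | step 10 | ethyl (4S)-4-hydroxy-2-methylidene-4-[(2S,3R)-3-methyl-3-[(trimethylsilyl)ethynyl]oxiran-2-yl]butanoate | C[Si](C)(C)C#C[C@@]1(C)O[C@H]1[C@@H](O)CC(=C)C(=O)OCC
F2 | step 10 | (5S)-3-methylidene-5-[(2S,3R)-3-methyl-3-[(trimethylsilyl)ethynyl]oxiran-2-yl]oxolan-2-one | C[Si](C)(C)C#C[C@@]1(C)O[C@H]1[C@H]1OC(=O)C(=C)C1
F3 | step 15 | 11,13-diol of 19 (O-11 cis to H-7) | C[Si](C)(C)C#C[C@@]1(C)O[C@H]1[C@H]1OC(=O)[C@](O)(CO)[C@@H]1[C@@H](O[Si](CC)(CC)CC)C[C@@H](C)COCc1ccc(OC)cc1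
F4 | step 15 | 13-acetoxy-11-hydroxy lactone from F3 | C[Si](C)(C)C#C[C@@]1(C)O[C@H]1[C@H]1OC(=O)[C@](O)(COC(C)=O)[C@@H]1[C@@H](O[Si](CC)(CC)CC)C[C@@H](C)COCc1ccc(OC)cc1
F5 | step 21 | terminal alkyne from 25 | C#C[C@@]1(C)O[C@H]1[C@H]1OC(=O)C(COC(C)=O)=C1[C@@H](O[Si](CC)(CC)CC)C[C@@H](C)COCc1ccc(OC)cc1
F6 | step 21 | vinyl oxirane with PMB ether | C=C[C@@]1(C)O[C@H]1[C@H]1OC(=O)C(COC(C)=O)=C1[C@@H](O[Si](CC)(CC)CC)C[C@@H](C)COCc1ccc(OC)cc1
F7 | step 21 | vinyl oxirane with free C1 alcohol | C=C[C@@]1(C)O[C@H]1[C@H]1OC(=O)C(COC(C)=O)=C1[C@@H](O[Si](CC)(CC)CC)C[C@@H](C)CO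
F8 | step 21 | vinyl oxirane with C1 aldehyde | C=C[C@@]1(C)O[C@H]1[C@H]1OC(=O)C(COC(C)=O)=C1[C@@H](O[Si](CC)(CC)CC)C[C@@H](C)C=O
F9 | step 21 | diene with C1 allylic alcohol (C1 epimers) | C=C[C@@]1(C)O[C@H]1[C@H]1OC(=O)C(COC(C)=O)=C1[C@@H](O[Si](CC)(CC)CC)C[C@@H](C)C(O)C=C
F10 | step 21 | (2E) isomer of 30 | CC[Si](CC)(CC)O[C@H]1C[C@@H](C)C(O)/C=C/[C@@]2(C)O[C@H]2[C@H]2OC(=O)C(COC(C)=O)=C12
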